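The anhydride ring is traced back to a 2(5H)-furanone, and the route rests on cutting its C3=C4 double bond into a phosphonate-stabilised carbanion at C3 and a methyl ketone at C4 that are already joined through the C2 ester oxygen. One base-mediated operation then closes the five-membered lactone and creates the tetrasubstituted C3=C4 alkene, with the carbonyl carbon C2 and the future carbonyl carbon C5 necessarily cis because both lie in the ring. The precursor is the 2-oxopropyl ester of a 2-(diethoxyphosphoryl)octadecanoic acid that already carries the (17S)-acetate; C5 is raised from CH2 to C=O afterwards through a silyloxyfuran.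

Key step: step 8

Remark: ring atoms are numbered O1, C2 (carbonyl next to the chain-bearing carbon), C3 (bears the chain), C4 (bears CH3), C5; the chain holds fourteen CH2 groups between ring and (S)-carbinol carbon (5 + 11 carbons from 3 and 1). The acetate is put on once in step 2, hence the acid-cleavable tert-butyl phosphonoacetate. Compounds 11, 12 and 14 are C2-epimer mixtures and 18 is a lactol-epimer mixture; all converge.

Step 1
Reactants: 1 11-bromoundecan-1-ol
Product: 2 benzyl 11-bromoundecyl ether
Conditions: BnOC(=NH)CCl3, TfOH (cat.), CH2Cl2/cyclohexane, 0 °C → rt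
Reagents that add atoms: benzyl 2,2,2-trichloroacetimidate, N=C(OCc1ccccc1)C(Cl)(Cl)Cl
Why: Acid-catalysed O-benzylation with a trichloroacetimidate (imidate alkylation) needs no alkoxide, so the primary bromide is not displaced.

Step 2
Reactants: 3 (S)-pent-4-yn-2-ol; 2 benzyl 11-bromoundecyl ether
Product: 6 (S)-16-(benzyloxy)hexadec-4-yn-2-yl acetate, via dilithio pentynolate 4 (not isolated), via lithium alkoxide 5 (not isolated)
Conditions: n-BuLi (2.0 equiv), THF/DMPU, –78 → –20 °C; then 2, –20 °C → rt; then Ac2O, 0 °C → rt
Reagents that add atoms: acetic anhydride, CC(=O)OC(C)=O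
Why: Alkylation of a terminal acetylide (SN2 at the primary bromide) by the dilithio species, in which carbon is far more nucleophilic than the lithium alkoxide, is followed by O-acylation of that alkoxide in the same flask, and since no bond to the carbinol carbon is made or broken the (S) configuration of 3 is carried over unchanged.

Step 3
Reactants: 6 (S)-16-(benzyloxy)hexadec-4-yn-2-yl acetate
Product: 7 (S)-16-hydroxyhexadecan-2-yl acetate
Conditions: H2 (1 atm), Pd/C, EtOAc/EtOH, rt
Reagents that add atoms: none
Why: Heterogeneous catalytic hydrogenation saturates the alkyne and hydrogenolysis cleaves the benzyl ether in the same operation, while the homopropargylic (not propargylic) acetate and its stereocentre are inert.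

Step 4
Reactants: 7 (S)-16-hydroxyhexadecan-2-yl acetate
Product: 8 (S)-16-iodohexadecan-2-yl acetate
Conditions: I2, PPh3, imidazole, CH2Cl2, 0 °C → rt
Reagents that add atoms: iodine, [I][I]
Why: Appel-type iodination converts the primary alcohol via its alkoxyphosphonium salt by SN2 under neutral conditions that leave the remote acetate untouched.

Step 5
Reactants: 8 (S)-16-iodohexadecan-2-yl acetate; 9 tert-butyl 2-(diethoxyphosphoryl)acetate
Product: 11 tert-butyl (17S)-17-acetoxy-2-(diethoxyphosphoryl)octadecanoate, via sodium phosphonoacetate enolate 10 (not isolated)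
Conditions: 9 (1.5 equiv), NaH (1.4 equiv), DMF, 0 °C → rt; then 8, 60 °C
Reagents that add atoms: none
Why: C-Alkylation of a phosphonate-stabilised ester enolate by a primary iodide (SN2) is standard, the excess of enolate over NaH suppresses dialkylation and leaves no strong base for the acetate, and the new C2 centre forms as both epimers, which is harmless because it becomes sp2 in step 8.

Step 6
Reactants: 11 tert-butyl (17S)-17-acetoxy-2-(diethoxyphosphoryl)octadecanoate
Product: 12 (17S)-17-acetoxy-2-(diethoxyphosphoryl)octadecanoic acid
Conditions: CF3CO2H/CH2Cl2 (1:3), rt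
Reagents that add atoms: none
Why: Acidolysis of a tert-butyl ester (E1 loss of isobutene from the protonated ester) proceeds at room temperature without touching the secondary acetate or the diethyl phosphonate.

Step 7
Reactants: 12 (17S)-17-acetoxy-2-(diethoxyphosphoryl)octadecanoic acid; 13 chloroacetone
Product: 14 2-oxopropyl (17S)-17-acetoxy-2-(diethoxyphosphoryl)octadecanoate
Conditions: KHCO3, NaI (cat.), DMF, rt
Reagents that add atoms: none
Why: O-Alkylation of a carboxylate by an α-halo ketone (SN2, iodide-catalysed) is fast, and bicarbonate is too weak a base to deprotonate the phosphonate α-carbon or to cleave the acetate.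

Step 8
Reactants: 14 2-oxopropyl (17S)-17-acetoxy-2-(diethoxyphosphoryl)octadecanoate
Product: 15 (S)-16-(4-methyl-2-oxo-2,5-dihydrofuran-3-yl)hexadecan-2-yl acetate
Conditions: LiCl, DBU, MeCN, 0 °C → rt
Reagents that add atoms: none
Why: Lithium coordination to the phosphoryl and ester oxygens makes the hydrogen on the phosphonate-bearing carbon of 14 (the future ring C3) acidic enough for DBU, and the stabilised carbanion adds to the ketone carbonyl of the 2-oxopropyl group to give a β-alkoxy phosphonate that closes to an oxaphosphetane and collapses with loss of diethyl phosphate, so the C3=C4 bond and the lactone ring arise in the same event. The closest known reaction type is the intramolecular Horner–Wadsworth–Emmons olefination of phosphonoacetates of α-hydroxy ketones to butenolides in its mild LiCl/amine variant. The furanone ring closes in the 5-exo-trig mode, the carbanion carbon attacking the ketone carbon while the carbonyl oxygen stays outside the new ring. No stereocentre is created: both epimers of 14 give the same planar C3, the alkene geometry is dictated by the ring because C2 and C5 are both ring atoms, and the remote (S)-acetate centre takes no part. The selectivity required is chemoselectivity for the phosphonate carbanion over the ketone enolate and over attack on either ester, and it is secured by the much higher acidity of the chelated P–CH–C=O unit towards a non-nucleophilic amine base and by the ease of five-membered ring closure.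

Step 9
Reactants: 15 (S)-16-(4-methyl-2-oxo-2,5-dihydrofuran-3-yl)hexadecan-2-yl acetate
Product: 16 (S)-16-{4-methyl-2-[(triisopropylsilyl)oxy]furan-3-yl}hexadecan-2-yl acetate
Conditions: i-Pr3SiOTf, Et3N, CH2Cl2, 0 °C → rt
Reagents that add atoms: triisopropylsilyl trifluoromethanesulfonate, CC(C)[Si](C(C)C)(C(C)C)OS(=O)(=O)C(F)(F)F
Why: Soft enolisation (O-silylation of the lactone carbonyl, then removal of a C5 proton by Et3N) gives the aromatic 2-silyloxyfuran as the thermodynamically preferred silyl dienol ether, and a simple acetate is not enolised under these conditions.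

Step 10
Reactants: 16 (S)-16-{4-methyl-2-[(triisopropylsilyl)oxy]furan-3-yl}hexadecan-2-yl acetate
Product: 18 (2S)-16-(5-hydroxy-4-methyl-2-oxo-2,5-dihydrofuran-3-yl)hexadecan-2-yl acetate, via silyl oxobutenoate 17 (not isolated)
Conditions: dimethyldioxirane (acetone solution), CH2Cl2, –78 °C; then Amberlyst-15, acetone/H2O, rt
Reagents that add atoms: dimethyldioxirane, CC1(C)OO1
Why: Oxygen transfer from the dioxirane to the electron-rich C5 terminus of the silyloxyfuran (oxyfunctionalisation of a silyl dienol ether, a vinylogous Rubottom-type oxidation) opens the ring to the silyl (Z)-4-oxobut-2-enoate, and hydrolysis of the silyl ester lets the acid add to the cis aldehyde to give the 5-hydroxybutenolide as a mixture of lactol epimers whose C5 centre is erased in step 11.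

Step 11
Reactants: 18 (2S)-16-(5-hydroxy-4-methyl-2-oxo-2,5-dihydrofuran-3-yl)hexadecan-2-yl acetate
Product: 19 (S)-16-(4-methyl-2,5-dioxo-2,5-dihydrofuran-3-yl)hexadecan-2-yl acetate
Conditions: [C5H5NH][CrO3Cl] (pyridinium chlorochromate), NaOAc, CH2Cl2, rt
Reagents that add atoms: none
Why: Oxidation of a cyclic hemiacetal to the carbonyl by a chlorochromate (hexavalent chromium, via a chromate ester) turns the lactol into the cyclic anhydride and leaves the acetate and the tetrasubstituted alkene alone.

Compound list
1 | 11-bromoundecan-1-ol | OCCCCCCCCCCCBr | starting material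
2 | benzyl 11-bromoundecyl ether, {[(11-bromoundecyl)oxy]methyl}benzene | BrCCCCCCCCCCCOCc1ccccc1 | intermediate
3 | (S)-pent-4-yn-2-ol | C[C@H](O)CC#C | starting material
4 | dilithium salt of (S)-pent-4-yn-2-ol (lithium alkoxide, lithium alkynide) | C[C@H]([O-])CC#[C-].[Li+].[Li+] | intermediate (not isolated)
5 | lithium (S)-16-(benzyloxy)hexadec-4-yn-2-olate | C[C@H]([O-])CC#CCCCCCCCCCCCOCc1ccccc1.[Li+] | intermediate (not isolated)
6 | (S)-16-(benzyloxy)hexadec-4-yn-2-yl acetate | CC(=O)O[C@@H](C)CC#CCCCCCCCCCCCOCc1ccccc1 | intermediate
7 | (S)-16-hydroxyhexadecan-2-yl acetate | CC(=O)O[C@@H](C)CCCCCCCCCCCCCCO | intermediate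
8 | (S)-16-iodohexadecan-2-yl acetate | CC(=O)O[C@@H](C)CCCCCCCCCCCCCCI | intermediate
9 | tert-butyl 2-(diethoxyphosphoryl)acetate | CCOP(=O)(CC(=O)OC(C)(C)C)OCC | starting material
10 | sodium enolate of tert-butyl 2-(diethoxyphosphoryl)acetate | CCOP(=O)(OCC)[CH-]C(=O)OC(C)(C)C.[Na+] | intermediate (not isolated)
11 | tert-butyl (17S)-17-acetoxy-2-(diethoxyphosphoryl)octadecanoate (both C2 epimers) | CC(=O)O[C@@H](C)CCCCCCCCCCCCCCC(C(=O)OC(C)(C)C)P(=O)(OCC)OCC | intermediate
12 | (17S)-17-acetoxy-2-(diethoxyphosphoryl)octadecanoic acid (both C2 epimers) | CC(=O)O[C@@H](C)CCCCCCCCCCCCCCC(C(=O)O)P(=O)(OCC)OCC | intermediate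
13 | chloroacetone (1-chloropropan-2-one) | CC(=O)CCl | starting material
14 | 2-oxopropyl (17S)-17-acetoxy-2-(diethoxyphosphoryl)octadecanoate (both C2 epimers) | CC(=O)O[C@@H](C)CCCCCCCCCCCCCCC(C(=O)OCC(C)=O)P(=O)(OCC)OCC | intermediate
15 | (S)-16-(4-methyl-2-oxo-2,5-dihydrofuran-3-yl)hexadecan-2-yl acetate | CC(=O)O[C@@H](C)CCCCCCCCCCCCCCC1=C(C)COC1=O | intermediate
16 | (S)-16-{4-methyl-2-[(triisopropylsilyl)oxy]furan-3-yl}hexadecan-2-yl acetate | CC(=O)O[C@@H](C)CCCCCCCCCCCCCCc1c(C)coc1O[Si](C(C)C)(C(C)C)C(C)C | intermediate
17 | triisopropylsilyl (2Z)-2-[(15S)-15-acetoxyhexadecyl]-3-methyl-4-oxobut-2-enoate | CC(=O)O[C@@H](C)CCCCCCCCCCCCCC/C(C(=O)O[Si](C(C)C)(C(C)C)C(C)C)=C(\C)C=O | intermediate (not isolated)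
18 | (2S)-16-(5-hydroxy-4-methyl-2-oxo-2,5-dihydrofuran-3-yl)hexadecan-2-yl acetate (both lactol epimers) | CC(=O)O[C@@H](C)CCCCCCCCCCCCCCC1=C(C)C(O)OC1=O | intermediate
19 | (S)-16-(4-methyl-2,5-dioxo-2,5-dihydrofuran-3-yl)hexadecan-2-yl acetate | CC(=O)O[C@@H](C)CCCCCCCCCCCCCCC1=C(C)C(=O)OC1=O | target

Total step count: 11.
Longest linear sequence: 11 steps (1 → 19); compounds 3, 9 and 13 enter as commercial inputs, so there is no side branch.

Steps most likely to fail

Step 8. The fully substituted carbanion may add too slowly to the ketone. Base-induced cleavage or acyl migration of the activated 2-oxopropyl ester, or aldol-type reaction through the ketone enolate, could then consume the substrate before olefination. The fallback couples the chain onto a preformed furanone instead of closing the ring, and sets out from iodide 8. Zinc insertion (Zn dust activated with BrCH2CH2Br and Me3SiCl, LiCl, THF, 40 °C) should give [(15S)-15-acetoxyhexadecyl]zinc iodide F1, which tolerates the acetate. In parallel, commercial 4-methylfuran-2(5H)-one is brominated (Br2, CH2Cl2) to 3,4-dibromo-4-methyldihydrofuran-2(3H)-one F2 and dehydrobrominated with Et3N to 3-bromo-4-methylfuran-2(5H)-one F3. Negishi coupling of F1 with F3 (PdCl2(dppf), THF, 50 °C) forms the C3–CH2 bond and comes back to the route at 15.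

Step 2. The sparingly soluble dilithio species may react sluggishly, elimination of HBr from the bromide by the basic alkynide may compete, and acylation in the same flask may be incomplete. The fallback brings the stereocentre in as an epoxide and makes the other C–C bond of the alkyne last; it sets out from 2. Displacement with LiC≡CH·H2NCH2CH2NH2 (lithium acetylide–ethylenediamine complex) in DMSO should give 13-(benzyloxy)tridec-1-yne F4. Its lithium alkynide (n-BuLi, THF, –78 °C) opens commercial (S)-2-methyloxirane at the CH2 terminus in the presence of BF3·OEt2 to give (S)-16-(benzyloxy)hexadec-4-yn-2-ol F5, with the C–O stereocentre untouched. Acetylation (Ac2O, pyridine, DMAP) comes back to the route at 6.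

Step 10. The dioxirane may oxidise beyond the first oxygen transfer, adventitious water may protodesilylate the silyloxyfuran back to 15, and hydrolysis of the bulky silyl ester may be slow enough for the acid to start cleaving the acetate. The fallback uses halogenation and substitution at C5 instead of oxygen transfer, and sets out from 16. Electrophilic bromination at C5 with N-bromosuccinimide (THF, –78 °C) should give (2S)-16-(5-bromo-4-methyl-2-oxo-2,5-dihydrofuran-3-yl)hexadecan-2-yl acetate F6. This pseudo-acid bromide is hydrolysed in aqueous acetone buffered with NaHCO3 and comes back to the route at 18.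

Further compounds
F1 | step 8 | [(15S)-15-acetoxyhexadecyl]zinc iodide | CC(=O)O[C@@H](C)CCCCCCCCCCCCCC[Zn]I
F2 | step 8 | 3,4-dibromo-4-methyldihydrofuran-2(3H)-one (racemic) | CC1(Br)COC(=O)C1Br
F3 | step 8 | 3-bromo-4-methylfuran-2(5H)-one | CC1=C(Br)C(=O)OC1
F4 | step 2 | 13-(benzyloxy)tridec-1-yne | C#CCCCCCCCCCCCOCc1ccccc1
F5 | step 2 | (S)-16-(benzyloxy)hexadec-4-yn-2-ol | C[C@H](O)CC#CCCCCCCCCCCCOCc1ccccc1
F6 | step 10 | (2S)-16-(5-bromo-4-methyl-2-oxo-2,5-dihydrofuran-3-yl)hexadecan-2-yl acetate | CC(=O)O[C@@H](C)CCCCCCCCCCCCCCC1=C(C)C(Br)OC1=O
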